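**Direct plan (as a thought)**

A direct plan would form the C7–C8 bond by a boron-mediated, auxiliary-controlled syn-aldol of the N-(aryloxyacetyl)oxazolidinone A1 with 3,4,5-trimethoxybenzaldehyde, giving imide A2.
It would then silylate the carbinol, cleave the auxiliary reductively to the primary alcohol A3, tosylate it, displace the tosylate with hydride and desilylate to reach the threo alcohol A4.
A Mitsunobu esterification to the 4-nitrobenzoate A5 and methanolysis would finally invert C7.
Its weakest parts would be:
(a) turning the auxiliary-bearing carbonyl into the C9 methyl (reduction, sulfonylation, hydride displacement, framed by silylation and desilylation): five operations that add no skeletal bond and no stereocentre;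
(b) the Mitsunobu inversion of the benzylic carbinol on late material, needed only because the aldol sets C7 in the wrong sense; at an electron-rich benzylic centre next to a hindered aryloxy carbon, ionisation, elimination and aryloxy participation would compete with clean SN2;
(c) the three-step installation of a stoichiometric auxiliary that is later discarded.

**Plan of the new route**

The target is cut first at C7–H, taking the carbinol back to the racemic ketone 7. It is then cut at the C8–O bond to ring B (phenoxide plus 2-bromoketone), at C8–Br, and at the ethyl–C7 bond of a nitrile addition.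
No ring is formed at any stage. Ring A (3,4,5-trimethoxyphenyl) and ring B (4-allyl-2,6-dimethoxyphenyl) are bought intact and joined through O–C8 in step 3.
The enabling feature is the C8–H bond, which sits between the C7 aryl ketone on ring A and the ether oxygen to ring B. It exchanges under mild base, so the enantiomers of 7 interconvert while a ketoreductase reduces only one of them, from one face.
Both stereocentres are therefore set in the last step from a racemate. C9 is a methyl from the outset (no redox detour), C7 is formed directly as S (no inversion), and no auxiliary or protecting group is used.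

Key step: step 4

Remark: neolignan numbering is used (C7 = carbinol carbon on ring A, C8 = carbon bearing the aryloxy group, C9 = methyl). The ketoreductase is assumed to come from a commercial screening panel; which member gives the (1S,2R) alcohol has to be found by screening.

Step 1
Reactants: 1 3,4,5-trimethoxybenzonitrile; 2 ethylmagnesium bromide
Product: 4 1-(3,4,5-trimethoxyphenyl)propan-1-one, via bromomagnesium ketimide 3 (not isolated)
Conditions: EtMgBr (1.5 equiv), THF, 0 °C → reflux; then 2 M HCl, rt
Reagents that add atoms: water, O
Why: Grignard addition to a nitrile stops at the N-magnesio ketimine, which cannot take up a second equivalent, and acidic hydrolysis of the imine should give the ketone; no stereocentre is involved.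

Step 2
Reactants: 4 1-(3,4,5-trimethoxyphenyl)propan-1-one
Product: 5 rac-2-bromo-1-(3,4,5-trimethoxyphenyl)propan-1-one
Conditions: CuBr2 (2.1 equiv), EtOAc/CHCl3 1:1, reflux
Reagents that add atoms: copper dibromide, Br[Cu]Br
Why: α-Bromination of an aryl alkyl ketone by divalent copper bromide runs through the copper-bound enol and should stop at the monobromide; the acyl group deactivates ring A toward nuclear bromination, and the new stereocentre is racemic on purpose.

Step 3
Reactants: 5 rac-2-bromo-1-(3,4,5-trimethoxyphenyl)propan-1-one; 6 4-allyl-2,6-dimethoxyphenol (methoxyeugenol)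
Product: 7 rac-2-(4-allyl-2,6-dimethoxyphenoxy)-1-(3,4,5-trimethoxyphenyl)propan-1-one
Conditions: K2CO3 (2 equiv), butan-2-one, 60 °C
Reagents that add atoms: none
Why: Williamson ether synthesis; the phenoxide of 6 displaces bromide by SN2 at the carbonyl-activated secondary carbon, the weak heterogeneous base should keep dehydrobromination and allyl isomerisation down, and C8 is left racemic because step 4 corrects it.

Step 4
Reactants: 7 rac-2-(4-allyl-2,6-dimethoxyphenoxy)-1-(3,4,5-trimethoxyphenyl)propan-1-one
Product: 10 (1S,2R)-2-(4-allyl-2,6-dimethoxyphenoxy)-1-(3,4,5-trimethoxyphenyl)propan-1-ol, via achiral enol 8 (not isolated), via (R)-ketone 9 (not isolated)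
Conditions: ketoreductase (NADPH-dependent alcohol dehydrogenase, EC 1.1.1, panel-selected for the (1S,2R)-alcohol), NADP+ (cat.), i-PrOH (15% v/v), DMSO (10% v/v), 0.1 M NaHCO3/Na2CO3 buffer pH 9.0–9.5, MgSO4 (2 mM), 35 °C, N2
Reagents that add atoms: none
Why: Proposed new method: the ketoreductase binds one enantiomer of ketone 7 and transfers the C4 hydride of NADPH to one face of the C7 carbonyl, while the unreacted (S)-ketone returns to the racemate through the achiral enol(ate) 8, because the C8–H bond between the ring A aryl ketone and the ring B aryloxy oxygen is exchanged by the pH 9 buffer, whereas the product carbinol has no acidifying carbonyl and keeps its C8 configuration (dynamic reductive kinetic resolution, with isopropanol regenerating NADPH and leaving as acetone). The closest known reaction types are ketoreductase dynamic kinetic resolutions of 2-substituted 3-oxo esters and 2-substituted cyclic ketones, transfer-hydrogenation dynamic kinetic resolutions of 2-substituted aryl ketones, and the NAD-dependent benzylic dehydrogenases of the bacterial aryl ether (lignin) pathway, which interconvert this same 2-aryloxy-1-arylpropanone/propanol motif. No ring is closed. C7 (S) is set by the carbonyl face that the active site presents to the cofactor, and C8 (R) by the enzyme's preference for the (R)-ketone 9 over its enantiomer, so both descriptors are chosen by screening a ketoreductase panel for the (1S,2R) product and neither is left to substrate bias. The step needs racemisation to outpace reduction of the slow enantiomer and needs the enzyme to tell apart two bulky groups at C7; the first should be secured by the doubly activated C8–H and the mildly basic buffer, the second by the different shapes of flat ring A and the branched C8 arm carrying the ortho,ortho-disubstituted ring B. A hydride-transfer enzyme should leave the allyl group of ring B untouched, whereas metal hydride catalysts tend to move such a double bond into conjugation.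

**Compound list**
1 | 3,4,5-trimethoxybenzonitrile | COc1cc(C#N)cc(OC)c1OC | starting material
2 | ethylmagnesium bromide | CC[Mg]Br | starting material
3 | bromomagnesium ketimide, N-(bromomagnesio)-1-(3,4,5-trimethoxyphenyl)propan-1-imine | CCC(=N[Mg]Br)c1cc(OC)c(OC)c(OC)c1 | intermediate
4 | 1-(3,4,5-trimethoxyphenyl)propan-1-one | CCC(=O)c1cc(OC)c(OC)c(OC)c1 | intermediate
5 | rac-2-bromo-1-(3,4,5-trimethoxyphenyl)propan-1-one | CC(Br)C(=O)c1cc(OC)c(OC)c(OC)c1 | intermediate
6 | 4-allyl-2,6-dimethoxyphenol (methoxyeugenol) | C=CCc1cc(OC)c(O)c(OC)c1 | starting material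
7 | rac-2-(4-allyl-2,6-dimethoxyphenoxy)-1-(3,4,5-trimethoxyphenyl)propan-1-one | C=CCc1cc(OC)c(OC(C)C(=O)c2cc(OC)c(OC)c(OC)c2)c(OC)c1 | intermediate
8 | enol of 7, 2-(4-allyl-2,6-dimethoxyphenoxy)-1-(3,4,5-trimethoxyphenyl)prop-1-en-1-ol (double-bond geometry not defined; present as its enolate at pH 9) | C=CCc1cc(OC)c(OC(C)=C(O)c2cc(OC)c(OC)c(OC)c2)c(OC)c1 | intermediate
9 | (R)-2-(4-allyl-2,6-dimethoxyphenoxy)-1-(3,4,5-trimethoxyphenyl)propan-1-one | C=CCc1cc(OC)c(O[C@H](C)C(=O)c2cc(OC)c(OC)c(OC)c2)c(OC)c1 | intermediate
10 | (1S,2R)-2-(4-allyl-2,6-dimethoxyphenoxy)-1-(3,4,5-trimethoxyphenyl)propan-1-ol | C=CCc1cc(OC)c(O[C@H](C)[C@@H](O)c2cc(OC)c(OC)c(OC)c2)c(OC)c1 | target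

**Step count**
Total steps: 4. Longest linear sequence: 4 steps (1 → 4 → 5 → 7 → 10; phenol 6 is bought).

**Steps most likely to fail, with fallbacks**

Step 4 (proposed new method). Racemisation of the ketone may be too slow relative to reduction, so that the resolution stalls near half conversion. Alternatively, no panel enzyme may accept a ketone with two bulky groups, or the hits may favour the threo series. The fallback uses the chiral pool and sets out from 6. A Mitsunobu reaction of 6 with ethyl (S)-lactate (PPh3, diisopropyl azodicarboxylate, THF, 0 °C → rt) should give, with inversion, ethyl (R)-2-(4-allyl-2,6-dimethoxyphenoxy)propanoate F1, which fixes C8 as R. Aminolysis with MeNH(OMe)·HCl and i-PrMgCl (THF, −20 °C) should give (R)-2-(4-allyl-2,6-dimethoxyphenoxy)-N-methoxy-N-methylpropanamide F2. Addition of 3,4,5-trimethoxyphenylmagnesium bromide F3 (from 5-bromo-1,2,3-trimethoxybenzene and Mg in THF) at 0 °C should stop at the chelated tetrahedral adduct and release the (R)-ketone 9 on work-up, now as an isolated compound. Chelation-controlled reduction with Zn(BH4)2 (Et2O, 0 °C) should deliver hydride to the zinc chelate of the carbonyl and aryloxy oxygens from the side of the C8 hydrogen, giving the anti (erythro) alcohol. The fallback comes back to the route at 10.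

Step 3. SN2 attack of the di-ortho-substituted phenoxide at a secondary carbon may be slow, so that loss of HBr from 5 or C-alkylation takes over. The fallback sets out from 6 and makes the ether bond at a primary carbon. Reaction with commercial 2-bromo-1-(3,4,5-trimethoxyphenyl)ethan-1-one (K2CO3, acetone, rt) should give 2-(4-allyl-2,6-dimethoxyphenoxy)-1-(3,4,5-trimethoxyphenyl)ethan-1-one F4, where no elimination is possible. Enolisation with LiN(SiMe3)2 (1.05 equiv, THF, −78 °C) and C-methylation with MeI then installs C9. The fallback comes back to the route at 7.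

Step 2. Bromination may run on to the α,α-dibromide or attack the electron-rich ring A. The fallback avoids any halogenation of a ring A ketone and forms the C7–ring A bond last; it sets out from 6. Alkylation with ethyl 2-bromopropanoate (K2CO3, DMF, 50 °C) should give rac-ethyl 2-(4-allyl-2,6-dimethoxyphenoxy)propanoate F5. Aminolysis with MeNH(OMe)·HCl and i-PrMgCl (THF, −20 °C) should give rac-2-(4-allyl-2,6-dimethoxyphenoxy)-N-methoxy-N-methylpropanamide F6. Addition of 3,4,5-trimethoxyphenylmagnesium bromide F3 (THF, 0 °C) then gives the ketone. The fallback comes back to the route at 7 and bypasses 4 and 5.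

**Further compounds**
F1 | step 4 | ethyl (R)-2-(4-allyl-2,6-dimethoxyphenoxy)propanoate | C=CCc1cc(OC)c(O[C@H](C)C(=O)OCC)c(OC)c1
F2 | step 4 | (R)-2-(4-allyl-2,6-dimethoxyphenoxy)-N-methoxy-N-methylpropanamide | C=CCc1cc(OC)c(O[C@H](C)C(=O)N(C)OC)c(OC)c1
F3 | step 4 | 3,4,5-trimethoxyphenylmagnesium bromide | COc1cc([Mg]Br)cc(OC)c1OC
F4 | step 3 | 2-(4-allyl-2,6-dimethoxyphenoxy)-1-(3,4,5-trimethoxyphenyl)ethan-1-one | C=CCc1cc(OC)c(OCC(=O)c2cc(OC)c(OC)c(OC)c2)c(OC)c1
F5 | step 2 | rac-ethyl 2-(4-allyl-2,6-dimethoxyphenoxy)propanoate | C=CCc1cc(OC)c(OC(C)C(=O)OCC)c(OC)c1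
F6 | step 2 | rac-2-(4-allyl-2,6-dimethoxyphenoxy)-N-methoxy-N-methylpropanamide | C=CCc1cc(OC)c(OC(C)C(=O)N(C)OC)c(OC)c1
A1 | direct plan | (S)-3-[2-(4-allyl-2,6-dimethoxyphenoxy)acetyl]-4-benzyloxazolidin-2-one | C=CCc1cc(OC)c(OCC(=O)N2[C@@H](Cc3ccccc3)COC2=O)c(OC)c1
A2 | direct plan | (S)-3-[(2S,3R)-2-(4-allyl-2,6-dimethoxyphenoxy)-3-hydroxy-3-(3,4,5-trimethoxyphenyl)propanoyl]-4-benzyloxazolidin-2-one | C=CCc1cc(OC)c(O[C@@H]([C@H](O)c2cc(OC)c(OC)c(OC)c2)C(=O)N2[C@@H](Cc3ccccc3)COC2=O)c(OC)c1
A3 | direct plan | (2R,3R)-2-(4-allyl-2,6-dimethoxyphenoxy)-3-[(tert-butyldimethylsilyl)oxy]-3-(3,4,5-trimethoxyphenyl)propan-1-ol | C=CCc1cc(OC)c(O[C@@H]([C@H](O[Si](C)(C)C(C)(C)C)c2cc(OC)c(OC)c(OC)c2)CO)c(OC)c1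
A4 | direct plan | (1R,2R)-2-(4-allyl-2,6-dimethoxyphenoxy)-1-(3,4,5-trimethoxyphenyl)propan-1-ol | C=CCc1cc(OC)c(O[C@H](C)[C@H](O)c2cc(OC)c(OC)c(OC)c2)c(OC)c1
A5 | direct plan | (1S,2R)-2-(4-allyl-2,6-dimethoxyphenoxy)-1-(3,4,5-trimethoxyphenyl)propyl 4-nitrobenzoate | C=CCc1cc(OC)c(O[C@H](C)[C@@H](OC(=O)c2ccc(cc2)[N+](=O)[O-])c2cc(OC)c(OC)c(OC)c2)c(OC)c1
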